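| flask | substrate | partner | free catalyst | remark | time |
|---|---|---|---|---|---|
| north-west | 0.17 M | 1.2 equiv | 1 mol% | run made earlier |  |
| east | 0.38 M | 1.2 equiv | 1 mol% | run made earlier |  |
| south | 0.25 M | 0.60 equiv | 1 mol% | run made earlier |  |
| flask | 0.25 M | 1.20 equiv | 1 mol% |  | 40 h |

- north-west (time / h: target / %, substrate / %): 5.00: 43.7, 55.5; 15.0: 46.7, 52.7; 25.0: 46.8, 52.6; 40.0: 46.5, 53.0
- east (time / h: target / %, substrate / %): 10.0: 60.6, 38.6; 20.0: 61.7, 38.0; 30.0: 61.1, 38.7; 40.0: 61.1, 37.8
- south (time / h: target / %, substrate / %): 5.00: 32.4, 68.1; 15.0: 32.3, 66.9; 25.0: 33.2, 66.6; 40.0: 32.6, 67.0

(each reading ± 0.5 percentage points)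

* why nothing more happens at 40 h, or that something still does (the partner has run out first / it is still moving / forward and back rates have come level / no working catalyst is left / all of the substrate has reacted)
* target at 40 h, in percent of the substrate charged

- the numbers in the tables scatter with a standard deviation of 0.5 percentage points
- the reaction counts as stopped when no species that holds the substrate changes by six tenths of a point or more over the second half of the time

Slowness does not hold these runs at their ends. The south run reads 32.4 % target after 5.00 h and 32.6 % after 40.0 h, inside a scatter of 0.5 percentage points. Yet 67.0 % of its substrate stands, and its partner charge less the target is 0.274 equiv. So I set time aside and read each plateau as substrate + partner ⇌ target at equilibrium, which is thermodynamic control.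

That leaves two amounts to compare: the substrate charge and a concentration I read from the plateaus. I take partner left as its charge less the target.

balance concentration = substrate × partner / target

north-west 0.142 M, east 0.138 M, south 0.141 M

Their mean is my balance concentration, one over the equilibrium constant: 0.141 M. Call r the substrate charge over it, e the equivalents of partner, and y the target as a fraction of the substrate charged.

y / r = (1 − y)(e − y)

At 1.20 equiv, the east run has r = 2.70 and holds more target than the north-west run at r = 1.21. This flask has r = 1.78, and the quadratic gives 54.0 %. The north-west run reads level from 15.0 h, so I expect this flask level at 40 h.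

The forecast says forward and back rates have come level, with 53.7 % target (range 52.8 % to 54.6 %), a little below my figure, on the ground that “One constant fits all three very different plateaus”.

The flask gives forward and back rates have come level, with 54.1 % target at 40 h.

    catalyst intermediate B ⇌ free catalyst + target (K = 0.140 M, k = 0.0661 s⁻¹)
    substrate + free catalyst ⇌ catalyst intermediate A (K = 1.20 M⁻¹, k = 0.660 M⁻¹ s⁻¹)
    partner + catalyst intermediate A ⇌ catalyst intermediate B (K = 43.4 M⁻¹, k = 0.368 M⁻¹ s⁻¹)

The flask ends with 45.4 % of its substrate and 54.5 % of its partner unbound, and these give a balance concentration of 0.137 M. I carry my reading to the neighbouring flask, charged with 0.42 M of substrate at the same equivalents. There r = 2.99, and the same quadratic gives 63.0 %. The neighbouring flask gives 62.9 % target, with 36 % of its substrate and 47 % of its partner still unbound.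

The data were computed on assumed constants; the scatter is artificial.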